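**Retrosynthetic overview**
1. Target 11 ⇐ aryl bromide acid 8: the C6 phenol is unmasked last from C6–Br by Pd-catalysed hydroxylation. The bromine also blocks the para position and survives the oxidations.
2. 8 ⇐ chroman 5: terminal (E)-CH3 → CO2H by SeO2 allylic oxidation, then TEMPO/Pinnick.
3. 5 ⇐ ortho-farnesyl phenol 4: the O1–C2 bond and the only stereocentre come from a metal-free, chiral Brønsted acid (IDPi) catalysed, cyclase-like 6-endo hydroalkoxylation (proposed new method).
4. 4 ⇐ 4-bromo-2-methylphenol 1 + (2E,6E)-farnesyl bromide 2 by ortho-C-alkylation of the phenolate.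
5. Ring order: the benzene ring is bought; the dihydropyran ring is the only ring made (step 2).

The target's stereocentre is (2R), and both chain alkenes are E.

In step 2, whichever antipode of the IDPi catalyst gives the (2R)-chroman is taken. The sense is checked on the first run (chiral HPLC/ECD of 5). The catalyst is a confined imidodiphosphorimidate built from two like-handed 3,3'-diaryl-BINOL phosphoryl units with P=N–SO2CF3 inner groups, the aryl wings tuned by screening.

**Step 1**
Reactants: 1 4-bromo-2-methylphenol; 2 (2E,6E)-farnesyl bromide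
Product: 4 4-bromo-2-methyl-6-[(2E,6E)-3,7,11-trimethyldodeca-2,6,10-trien-1-yl]phenol, via sodium 4-bromo-2-methylphenolate 3 (not isolated)
Conditions: NaH (1.05 equiv), toluene, 0 °C to rt; then 2 (0.9 equiv), rt, 16 h
Reagents that add atoms: none
Why: Ortho-C-alkylation of a phenolate: the aggregated sodium phenolate in a non-coordinating solvent attacks the allylic bromide through its ortho carbon (SN2, no allylic transposition, E,E geometry kept), C6 is the only free ortho site and the para site is blocked by Br; no stereocentre is formed.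

**Step 2**
Reactants: 4 4-bromo-2-methyl-6-[(2E,6E)-3,7,11-trimethyldodeca-2,6,10-trien-1-yl]phenol
Product: 5 (2R)-6-bromo-2-[(3E)-4,8-dimethylnona-3,7-dien-1-yl]-2,8-dimethyl-3,4-dihydro-2H-chromene
Conditions: IDPi (5 mol %; the antipode that gives 2R), cyclohexane, 30 °C, 48 h
Reagents that add atoms: none
Why: Proposed new method: a confined chiral IDPi Brønsted acid acts as a small-molecule tocopherol cyclase in an asymmetric intramolecular hydroalkoxylation (6-endo-trig, Markovnikov) – the phenolic OH hydrogen-bonds to a basic sulfonyl/phosphoryl oxygen of the catalyst anion while the acidic N–H protonates C2' of the only alkene that can reach the oxygen through a six-membered chair, so protonation and C3'–O bond formation are a concerted, asynchronous anti addition inside the chiral pocket, which tells the two alkene faces apart by sending the long homoprenyl tail out through the pocket channel and holding the C3' methyl against the wall, setting C2 as R; the two remote trisubstituted alkenes have no internal nucleophile, there is no cation-stabilising fluoroalcohol in the non-polar medium, and the para-bromine lowers arene nucleophilicity, so tail-initiated polyene cyclisation should be disfavoured; closest known reaction type: IDPi-catalysed asymmetric intramolecular hydroalkoxylation of unactivated alkenols to 2,2-disubstituted tetrahydrofurans (mechanistic model: the enzymatic tocopherol-cyclase ring closure).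

**Step 3**
Reactants: 5 (2R)-6-bromo-2-[(3E)-4,8-dimethylnona-3,7-dien-1-yl]-2,8-dimethyl-3,4-dihydro-2H-chromene
Product: 6 (2E,6E)-9-[(2R)-6-bromo-2,8-dimethyl-3,4-dihydro-2H-chromen-2-yl]-2,6-dimethylnona-2,6-dien-1-ol
Conditions: SeO2 (0.3 equiv), t-BuOOH (2.5 equiv, in decane), salicylic acid (0.1 equiv), CH2Cl2, 0 °C to rt; stopped at about 60 % conversion, 5 recycled
Reagents that add atoms: tert-butyl hydroperoxide, CC(C)(C)OO (stoichiometric oxygen source); selenium dioxide, O=[Se]=O (catalytic oxygen-transfer agent)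
Why: Sharpless-type Riley allylic oxidation (ene reaction with SeO2, then [2,3]-sigmatropic shift) attacks the terminal, most electron-rich and least hindered trisubstituted alkene at its E-methyl and gives the (E)-allylic alcohol; C2 and the aryl bromide are untouched.

**Step 4**
Reactants: 6 (2E,6E)-9-[(2R)-6-bromo-2,8-dimethyl-3,4-dihydro-2H-chromen-2-yl]-2,6-dimethylnona-2,6-dien-1-ol
Product: 8 (2E,6E)-9-[(2R)-6-bromo-2,8-dimethyl-3,4-dihydro-2H-chromen-2-yl]-2,6-dimethylnona-2,6-dienoic acid, via (2E,6E)-dienal 7 (not isolated)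
Conditions: TEMPO (0.1 equiv), PhI(OAc)2 (1.1 equiv), CH2Cl2, rt; then t-BuOH/H2O, 2-methyl-2-butene (10 equiv), NaH2PO4, NaClO2, 0 °C to rt
Reagents that add atoms: sodium chlorite, [Na+].[O-]Cl=O
Why: TEMPO/PhI(OAc)2 oxidation of the allylic alcohol to the enal followed by Pinnick oxidation, with 2-methyl-2-butene scavenging HOCl, gives the acid without touching the trisubstituted alkenes or their E geometry; the ring positions ortho and para to the ether oxygen are blocked (Me, Br), so the arene is not chlorinated, and C2 is not affected.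

**Step 5**
Reactants: 8 (2E,6E)-9-[(2R)-6-bromo-2,8-dimethyl-3,4-dihydro-2H-chromen-2-yl]-2,6-dimethylnona-2,6-dienoic acid
Product: 11 (2E,6E)-9-[(2R)-6-hydroxy-2,8-dimethyl-3,4-dihydro-2H-chromen-2-yl]-2,6-dimethylnona-2,6-dienoic acid (target), via potassium carboxylate of the bromo acid 9 (not isolated), via dipotassium phenolate-carboxylate of the target 10 (not isolated)
Conditions: Pd2(dba)3 (2 mol %), tBuXPhos (8 mol %), KOH (4 equiv), 1,4-dioxane/H2O 1:1, degassed, 90 °C; then 1 M HCl, 0 °C
Reagents that add atoms: potassium hydroxide, [K+].[OH-]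
Why: Pd-catalysed C–O coupling of the aryl bromide with hydroxide (Buchwald-type hydroxylation with a bulky biaryl phosphine) turns C6–Br into the phenol while the acid rides through as its carboxylate and the trisubstituted alkenes are poor Heck partners; acidification frees the target, and the quaternary C2 cannot epimerise.

**Compound list**
1 | 4-bromo-2-methylphenol | Cc1cc(Br)ccc1O | starting material
2 | (2E,6E)-farnesyl bromide, (2E,6E)-1-bromo-3,7,11-trimethyldodeca-2,6,10-triene | CC(C)=CCC/C(C)=C/CC/C(C)=C/CBr | starting material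
3 | sodium 4-bromo-2-methylphenolate (not isolated) | Cc1cc(Br)ccc1[O-].[Na+] | intermediate
4 | 4-bromo-2-methyl-6-[(2E,6E)-3,7,11-trimethyldodeca-2,6,10-trien-1-yl]phenol | CC(C)=CCC/C(C)=C/CC/C(C)=C/Cc1cc(Br)cc(C)c1O | intermediate
5 | (2R)-6-bromo-2-[(3E)-4,8-dimethylnona-3,7-dien-1-yl]-2,8-dimethyl-3,4-dihydro-2H-chromene | C/C(=C\CC[C@]1(C)CCc2cc(Br)cc(C)c2O1)CCC=C(C)C | intermediate
6 | (2E,6E)-9-[(2R)-6-bromo-2,8-dimethyl-3,4-dihydro-2H-chromen-2-yl]-2,6-dimethylnona-2,6-dien-1-ol | C/C(=C\CC[C@]1(C)CCc2cc(Br)cc(C)c2O1)CC/C=C(\C)CO | intermediate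
7 | (2E,6E)-9-[(2R)-6-bromo-2,8-dimethyl-3,4-dihydro-2H-chromen-2-yl]-2,6-dimethylnona-2,6-dienal (not isolated) | C/C(=C\CC[C@]1(C)CCc2cc(Br)cc(C)c2O1)CC/C=C(\C)C=O | intermediate
8 | (2E,6E)-9-[(2R)-6-bromo-2,8-dimethyl-3,4-dihydro-2H-chromen-2-yl]-2,6-dimethylnona-2,6-dienoic acid | C/C(=C\CC[C@]1(C)CCc2cc(Br)cc(C)c2O1)CC/C=C(\C)C(=O)O | intermediate
9 | potassium (2E,6E)-9-[(2R)-6-bromo-2,8-dimethyl-3,4-dihydro-2H-chromen-2-yl]-2,6-dimethylnona-2,6-dienoate (not isolated) | C/C(=C\CC[C@]1(C)CCc2cc(Br)cc(C)c2O1)CC/C=C(\C)C(=O)[O-].[K+] | intermediate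
10 | dipotassium salt (phenolate and carboxylate) of the target (not isolated) | C/C(=C\CC[C@]1(C)CCc2cc([O-])cc(C)c2O1)CC/C=C(\C)C(=O)[O-].[K+].[K+] | intermediate
11 | (2E,6E)-9-[(2R)-6-hydroxy-2,8-dimethyl-3,4-dihydro-2H-chromen-2-yl]-2,6-dimethylnona-2,6-dienoic acid | C/C(=C\CC[C@]1(C)CCc2cc(O)cc(C)c2O1)CC/C=C(\C)C(=O)O | target

**Step count**
Total: 5 steps. Longest linear sequence: 5 steps (from 1 or 2).

**Steps most likely to fail**

Step 2 (the new method). The pocket has to tell CH3 from CH2R at the cationic carbon, so the ee may be low. The acid may also start tail-to-head polycyclisation at a remote alkene. Fallback with known chemistry, setting out from 4: the ring is closed with an achiral acid (p-TsOH·H2O 10 mol %, toluene, rt), the classical chroman closure of ortho-prenylated phenols. This gives the racemate, that is 5 together with its mirror image, the (2S)-chroman F1. The two are separated by preparative chiral SFC on an amylose carbamate phase, with the aryl bromide as chromophore. The (2R) fraction is 5, where the route is rejoined.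

Step 3 (SeO2 oxidation). Yield is typically moderate, and the internal alkene or over-oxidation can compete. Fallback, setting out from 5 and replacing C–H oxidation by C=C cleavage and olefination: NBS in THF/H2O at 0 °C gives the terminal bromohydrin F2 selectively, as is usual for polyprenyl chains. K2CO3 in MeOH closes it to the terminal epoxide F3. HIO4·2H2O in THF/Et2O cleaves this to the trisnor aldehyde F4 with loss of acetone. The stabilised ylide Ph3P=C(CH3)CO2Et in CH2Cl2 gives the (E)-configured ethyl ester F5. LiOH in THF/MeOH/H2O then gives the acid 8, where the route is rejoined (6 and 7 are bypassed).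

Step 5 (late-stage Pd hydroxylation). It runs on a free acid, and the product phenolate is air-sensitive in hot base. Fallback, setting out from 8 and making the C–O bond by way of a C–B bond: Miyaura borylation (Pd(dppf)Cl2, B2pin2, KOAc, dioxane, 80 °C) gives the aryl pinacol boronate F6. Mild oxidation with NaBO3·4H2O in THF/H2O at rt, then acidic work-up, gives the target 11.

**Further compounds**
F1 | step 2 | (2S)-6-bromo-2-[(3E)-4,8-dimethylnona-3,7-dien-1-yl]-2,8-dimethyl-3,4-dihydro-2H-chromene | C/C(=C\CC[C@@]1(C)CCc2cc(Br)cc(C)c2O1)CCC=C(C)C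
F2 | step 3 | (6E)-3-bromo-9-[(2R)-6-bromo-2,8-dimethyl-3,4-dihydro-2H-chromen-2-yl]-2,6-dimethylnon-6-en-2-ol (both C3 epimers) | C/C(=C\CC[C@]1(C)CCc2cc(Br)cc(C)c2O1)CCC(Br)C(C)(C)O
F3 | step 3 | (2R)-6-bromo-2-[(3E)-6-(3,3-dimethyloxiran-2-yl)-4-methylhex-3-en-1-yl]-2,8-dimethyl-3,4-dihydro-2H-chromene (both oxirane epimers) | C/C(=C\CC[C@]1(C)CCc2cc(Br)cc(C)c2O1)CCC3OC3(C)C
F4 | step 3 | (4E)-7-[(2R)-6-bromo-2,8-dimethyl-3,4-dihydro-2H-chromen-2-yl]-4-methylhept-4-enal | C/C(=C\CC[C@]1(C)CCc2cc(Br)cc(C)c2O1)CCC=O
F5 | step 3 | ethyl (2E,6E)-9-[(2R)-6-bromo-2,8-dimethyl-3,4-dihydro-2H-chromen-2-yl]-2,6-dimethylnona-2,6-dienoate | C/C(=C\CC[C@]1(C)CCc2cc(Br)cc(C)c2O1)CC/C=C(\C)C(=O)OCC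
F6 | step 5 | (2E,6E)-9-[(2R)-2,8-dimethyl-6-(4,4,5,5-tetramethyl-1,3,2-dioxaborolan-2-yl)-3,4-dihydro-2H-chromen-2-yl]-2,6-dimethylnona-2,6-dienoic acid | C/C(=C\CC[C@]1(C)CCc2cc(B3OC(C)(C)C(C)(C)O3)cc(C)c2O1)CC/C=C(\C)C(=O)O
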